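## Analysis of the target

Target 27 is a sesquineolignan built from three C6 units. Rings C and D form a 2,3-dihydrobenzofuran (O1, C2, C3, C3a, C4 to C7, C7a) with a formyl group at C5, a methoxy group at C7, a hydroxymethyl group at C3 and ring B (3,5-dimethoxy-4-oxyphenyl) at C2. The 4-oxygen of ring B is bound to C8′ of a propane-1,3-diol arm whose carbinol carbon C7′ carries ring A (4-hydroxy-3-methoxyphenyl) and whose C9′ is a CH2OH group. The four stereocentres fall into two pairs: C2 (R) and C3 (S) are trans on ring D, and C7′ (S) and C8′ (R) are erythro, that is anti when the chain ring A–C7′–C8′–C9′ is drawn as a zigzag. Ring B insulates the pairs from each other, so each must be set in the absolute sense. The sensitive sites are the aldehyde, the ring A phenol para to a benzylic alcohol (ionisation, quinone methide formation) and the benzylic ether C2–O1 para to the ring B oxygen (ring opening under acid, and under base once that oxygen is a free phenol). The ring B oxygen lies between two methoxy groups and is a poor nucleophile towards a secondary carbon, so the C8′–O bond is hard to make directly. The strategy rests on the pattern at C3: it carries C3a of ring C and an exocyclic one-carbon unit and is flanked by C2, which carries ring B and O1. This is what remains when C4 of a 2-arylchroman-4-one is pushed out of the ring by a shift of the ring C carbon from C4 to C3.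

## Retrosynthetic reasoning

**Arm.** 27 is traced back to the protected diol 25 (two silyl ethers, one dimethyl acetal) and 25 to imide 24 by reductive removal of the auxiliary, which turns the acyl carbon into C9′. In 24 the C7′–C8′ bond is cut. This is the only cut that creates both arm stereocentres in one carbon–carbon bond formation and leaves the awkward C8′–O bond intact. It leads to aryloxyacetyl imide 20 and silylated aldehyde 22, made from vanillin 21. The forward reaction must be an anti-selective glycolate aldol addition under absolute control of the (4R)-benzyl auxiliary. It must also tolerate the acetal, two silyl ethers and the benzylic ether of ring D, which excludes strongly Lewis acidic enolisation.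

**Aryl ether.** In 20 the O–CH2 bond of the glycolate is cut to phenol 17 and bromoacetyl imide 19, made from oxazolidinone 18. The hindered ring B oxygen is thereby alkylated at a primary, carbonyl-activated carbon instead of at C8′, and the auxiliary arrives with the two-carbon unit.

**Adjusting the core.** 17 goes back through 16, 15, 14 and 13 to diester 12. Both oxidised carbons of 12 are esters, so one hydride reduction gives the C3 hydroxymethyl group and a benzylic alcohol at C5, and only the latter is oxidised to the aldehyde. The aldehyde is masked as a dimethyl acetal and the primary alcohol as a silyl ether before the aryl mesylate is cleaved. The reason is that the amide base, the later enolate and the hydride would attack a free aldehyde, and a free alkoxide would capture the sulfene released from the mesylate.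

**Ring contraction.** In 12 the bond C3–C3a is cut and C3a is reconnected to the C3 ester carbon, which returns that carbon to the ring as C4 of flavanone 9. The cut trades a trans-2,3-disubstituted five-membered ring with two stereocentres for a six-membered ring with the single stereocentre C2, for which a catalytic asymmetric synthesis exists. C3 then follows from C2 through a stereospecific 1,2-shift. The forward reaction must move the ring C carbon from C4 to C3 under oxidation at C3 without shifting ring B, dehydrogenating to the flavone or opening the pyranone. Ring B therefore enters as its mesylate, which makes it a poor migrating group and a poor stabiliser of positive charge at C2 and which survives strong acid. The esters are methyl esters so that the methanolic medium cannot scramble them.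

**Flavanone.** In 9 the C2–aryl bond is cut to chromone 5 and arylboronic acid 8. The conjugate addition has to set C2 as R. It runs without base, so the product cannot racemise by ring opening to the chalcone, a real danger for a flavanone whose ring oxygen is para to an ester.

**Building blocks.** 5 is traced to o-hydroxyacetophenone 3 by one-carbon homologation through enaminone 4 and acid ring closure. The acetyl group of 3 is not introduced by a Fries rearrangement: hot Lewis acid next to an ortho-methoxyphenol unit, and a competing directing effect para to the methoxy group, would make that step unreliable. Instead the acetyl, hydroxyl and methoxy groups are bought in place in 1, and the ester carbon is added para to the phenol by bromination to 2 and carbonylation. 8 comes from bromophenol 6 by mesylation to 7 and borylation of the carbon–bromine bond.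

## Alternatives that were turned down

**Alternative 1:** The disconnection is the C7′–O bond of the arm, with C8′ and its aryl ether already in place and ring B carried as an aldehyde on which rings C and D would be built afterwards. In the forward key step a high-potential quinone abstracts hydride from the C7′ methylene of the open-chain tert-butyl carbonate A2. The carbonyl oxygen of the carbonate closes onto the benzylic cation with loss of the tert-butyl group, giving the six-membered cyclic carbonate A1 with aryl and aryloxy groups trans, a masked erythro diol.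
- For it: C7′ is set from C8′ by substrate control through a ring, with no auxiliary. The benzylic oxygen comes directly from a C–H bond, and the carbonate protects both arm hydroxyl groups at once.
- Against it: the key step solves the easier half of the molecule. C8′ must first be made enantiopure with the hindered aryl ether already attached. The cation at C7′ lies next to the inductively withdrawing aryloxy carbon and is supported only by a silyloxy donor, so hydride abstraction may be slow. The trans preference rests on a modest conformational bias of a six-membered ring. The dihydrobenzofuran, with its two stereocentres, would then have to be built on the aldehyde of A1 beside a benzylic carbonate that ionises easily.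
- Comparison: on the arm this alternative is the stronger, since the chosen route uses an aldol step that extends known chemistry. The chosen strategy offers instead a catalytic, checkable entry to the absolute configuration of the core and a precedented ring contraction that derives C3 from C2.

**Alternative 2:** The disconnection cuts C2–C3 and C2–O1 of ring D. C2 with ring B comes from a benzylsulfonium ylide, and ring C with C3 from an o-quinone methide. In the forward key step base eliminates sulfinate from sulfone A4 to give the quinone methide and deprotonates the chiral sulfonium salt A5 (drawn with a C2-symmetric thiolane as an example). Conjugate addition of the ylide forms C2–C3, and the phenoxide displaces the sulfide at C2 to give the trans dihydrobenzofuran A3.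
- For it: it is the most convergent plan. Two bonds, ring D and both stereocentres are made in one step, and C3 already carries its CH2O group at the right oxidation level.
- Against it: the absolute configuration depends on a stoichiometric chiral sulfide, whose facial control over an acyclic, semi-stabilised ylide on an electron-rich benzyl group is less secure than a catalytic conjugate addition to a rigid chromone. The sulfonium salt A5 can ionise at its electron-rich benzylic carbon. The quinone methide from A4 has hydrogens next to the methide carbon and can tautomerise to a vinylphenol before the ylide arrives. A3 carries bromine where the aldehyde is needed, which costs a later metalation and formylation.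
- Comparison: this alternative is shorter to the core and more convergent. The chosen strategy offers an enantioselectivity that is set by a catalyst and can be measured at flavanone 9 before material is committed, and the C5 carbon is in place from the start.

**Alternative 3:** The disconnection is the C2–O1 bond, made from a C2–H bond. In the forward key step, constant-current electrolysis at a carbon anode in a fluorinated alcohol with a tetraalkylammonium hexafluorophosphate oxidises ring B of the 2,3-diarylpropyl pivalate A7. C2 loses a proton and a second electron, and the ring C phenol adds to the cation to give the trans dihydrobenzofuran A6.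
- For it: the closure is biomimetic and favours trans both kinetically and thermodynamically. Only the stereocentre of A7 must be made by asymmetric synthesis, the aldehyde and the C3 oxygen are already at the right level, and no oxidant waste is formed.
- Against it: the step would be a new reaction for this substrate type. The anode must oxidise ring B and not the free phenol of ring C, the aldehyde or the allyl ether. The product A6 keeps the electron-rich ring B and has a C2–H bond that is both benzylic and α to oxygen, so further oxidation to the benzofuran, which destroys both stereocentres, is a built-in competitor.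
- Comparison: in step count and in avoiding protecting-group changes on ring B this alternative is stronger. The chosen strategy offers a key step with close precedent on flavanones, and it keeps ring B electron-poor at the moment of oxidation so that the new stereocentres are not exposed to over-oxidation.

Key step: step 7

Remark: compounds 1, 6, 18 and 21 are taken to be commercial, and the (S)-configured pyridine–oxazoline ligand is assumed to give the 2R flavanone, as its facial preference with cyclic enones implies.

## Route

Step 1
Reactants: 1 1-(2-hydroxy-3-methoxyphenyl)ethan-1-one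
Product: 2 1-(5-bromo-2-hydroxy-3-methoxyphenyl)ethan-1-one
Conditions: NBS, MeCN, 0 °C to rt
Reagents that add atoms: N-bromosuccinimide, O=C1CCC(=O)N1Br
Why: Electrophilic aromatic bromination; the position para to the phenol and meta to the acetyl group is the only activated open site, both ortho positions being blocked.

Step 2
Reactants: 2 1-(5-bromo-2-hydroxy-3-methoxyphenyl)ethan-1-one
Product: 3 methyl 3-acetyl-4-hydroxy-5-methoxybenzoate
Conditions: Pd(OAc)2 (cat.), Xantphos, CO (1 atm), Et3N, MeOH/DMF, 70 °C
Reagents that add atoms: carbon monoxide, [C-]#[O+]; methanol, CO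
Why: Palladium-catalysed methoxycarbonylation of an aryl bromide (oxidative addition of zerovalent palladium, CO insertion, methanolysis of the acyl palladium species); phenol and ketone are spectators.

Step 3
Reactants: 3 methyl 3-acetyl-4-hydroxy-5-methoxybenzoate
Product: 5 methyl 8-methoxy-4-oxo-4H-chromene-6-carboxylate, via enaminone 4 (not isolated)
Conditions: Me2NCH(OMe)2, toluene, 100 °C; then conc. HCl, CH2Cl2, 40 °C
Reagents that add atoms: N,N-dimethylformamide dimethyl acetal, COC(OC)N(C)C
Why: Condensation of the acetyl methyl group with the amide acetal gives the enaminone; acid then brings about conjugate addition of the phenol and loss of dimethylamine (enaminone route to chromones).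

Step 4
Reactants: 6 4-bromo-2,6-dimethoxyphenol
Product: 7 4-bromo-2,6-dimethoxyphenyl methanesulfonate
Conditions: MsCl, Et3N, CH2Cl2, 0 °C
Reagents that add atoms: methanesulfonyl chloride, CS(=O)(=O)Cl
Why: O-Sulfonylation of the phenol; the mesylate is the electron-withdrawing, acid-stable mask that ring B needs in step 7.

Step 5
Reactants: 7 4-bromo-2,6-dimethoxyphenyl methanesulfonate
Product: 8 [4-(methanesulfonyloxy)-3,5-dimethoxyphenyl]boronic acid
Conditions: B2(OH)4, Pd(OAc)2 (cat.), XPhos, KOAc, EtOH, 80 °C
Reagents that add atoms: tetrahydroxydiboron, OB(O)B(O)O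
Why: Miyaura-type borylation with tetrahydroxydiboron gives the boronic acid directly; zerovalent palladium inserts into the C–Br bond, the aryl mesylate between two methoxy groups being far less reactive.

Step 6
Reactants: 5 methyl 8-methoxy-4-oxo-4H-chromene-6-carboxylate; 8 [4-(methanesulfonyloxy)-3,5-dimethoxyphenyl]boronic acid
Product: 9 methyl (2R)-2-[4-(methanesulfonyloxy)-3,5-dimethoxyphenyl]-8-methoxy-4-oxo-3,4-dihydro-2H-chromene-6-carboxylate
Conditions: Pd(OCOCF3)2 (5 mol%), (S)-4-tert-butyl-2-(pyridin-2-yl)-4,5-dihydrooxazole (6 mol%), NH4PF6, H2O, ClCH2CH2Cl, 60 °C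
Reagents that add atoms: none
Why: Asymmetric conjugate addition of an arylboronic acid to a chromone under cationic divalent palladium and a pyridine–oxazoline ligand (transmetalation, enantio-determining insertion of C2=C3 into the aryl–palladium bond, protonolysis of the palladium enolate by water). The tert-butyl group of the ligand blocks one face of the enone, and the (S)-ligand is expected to give 2R; should the sense prove opposite, the antipodal ligand is used. No base is present, so the product cannot racemise by ring opening.

Step 7
Reactants: 9 (2R)-flavanone with ring B mesylate and ring C methyl ester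
Product: 12 dimethyl (2R,3R)-2-[4-(methanesulfonyloxy)-3,5-dimethoxyphenyl]-7-methoxy-2,3-dihydro-1-benzofuran-3,5-dicarboxylate, via enol ether 10 (not isolated), via iodanyl ketal 11 (not isolated)
Conditions: PhI(OAc)2 (1.2 equiv), conc. H2SO4 (2 equiv), HC(OMe)3, 0 °C to rt
Reagents that add atoms: trimethyl orthoformate, COC(OC)OC
Why: Acid and the orthoester convert the C4 ketone into enol ether 10; PhI(OAc)2 attacks C3 of 10 on the face away from the C2 aryl group and methanol closes the oxocarbenium ion, giving ketal 11 with the iodanyl group and ring B trans and both equatorial. In 11 the ring bond C4–C4a is antiperiplanar to C3–I, so the ring C carbon moves from C4 to C3 as iodobenzene leaves; this forms the C3–C3a bond, and C4 leaves the ring as a dimethoxycarbenium ion that is demethylated to the methyl ester. The closest known reaction type is the oxidative ring contraction of flavanones to methyl 2-aryl-2,3-dihydrobenzofuran-3-carboxylates with trivalent iodine or trivalent thallium reagents in trimethyl orthoformate, a cyclic case of the oxidative 1,2-aryl shift of aryl ketones to arylacetic esters. Ring D is thus formed by contraction of the pyranone through a 1,2-aryl shift; no open-chain precursor cyclises. The new stereocentre C3 is controlled by C2: migration proceeds with inversion at C3, anti to an iodane that is trans to ring B, which places the ester carbon trans to ring B, and C2 itself is not touched. The step needs the shift of ring C to outrun a 2,3-shift of ring B (isoflavone), loss of iodobenzene by elimination (flavone) or by methanol substitution at C3, and acid-induced opening of the pyranone, which would racemise C2. The ketal (two methoxy groups pushing at C4, no enolisable carbonyl left, iodane held equatorial), the ring oxygen ortho to the migrating carbon and the mesylate, which makes ring B a poor migrating group and a poor cation stabiliser, work for the desired path. The ring C ester, para to O1, is the one feature that works against it.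

Step 8
Reactants: 12 trans dihydrobenzofuran diester
Product: 13 4-[(2R,3S)-3,5-bis(hydroxymethyl)-7-methoxy-2,3-dihydro-1-benzofuran-2-yl]-2,6-dimethoxyphenyl methanesulfonate
Conditions: i-Bu2AlH (excess), CH2Cl2, −78 to 0 °C; aq. KNaC4H4O6
Reagents that add atoms: none
Why: Hydride reduction of both methyl esters to primary alcohols. The reagent is Lewis acidic and not basic, so the acidic C3–H (α to the ester, β to the ring oxygen) is neither epimerised nor lost in an E1cB ring opening, and the aryl mesylate is left alone at low temperature.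

Step 9
Reactants: 13 diol mesylate
Product: 14 4-[(2R,3S)-5-formyl-3-(hydroxymethyl)-7-methoxy-2,3-dihydro-1-benzofuran-2-yl]-2,6-dimethoxyphenyl methanesulfonate
Conditions: MnO2 (activated, excess), CH2Cl2, rt
Reagents that add atoms: none
Why: Chemoselective oxidation of the benzylic alcohol at C5; the non-benzylic C3 hydroxymethyl group is not oxidised by MnO2.

Step 10
Reactants: 14 hydroxy aldehyde mesylate
Product: 15 4-[(2R,3S)-5-(dimethoxymethyl)-3-(hydroxymethyl)-7-methoxy-2,3-dihydro-1-benzofuran-2-yl]-2,6-dimethoxyphenyl methanesulfonate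
Conditions: HC(OMe)3, PPTS (cat.), MeOH, rt; Et3N quench
Reagents that add atoms: trimethyl orthoformate, COC(OC)OC
Why: Acid-catalysed acetalisation of the aryl aldehyde with the orthoester as water scavenger; with ring B still mesylated, the benzylic ether of ring D tolerates the mild acid.

Step 11
Reactants: 15 hydroxy acetal mesylate
Product: 16 4-[(2R,3S)-3-{[(tert-butyldimethylsilyl)oxy]methyl}-5-(dimethoxymethyl)-7-methoxy-2,3-dihydro-1-benzofuran-2-yl]-2,6-dimethoxyphenyl methanesulfonate
Conditions: TBSCl, imidazole, DMF, rt
Reagents that add atoms: tert-butyldimethylsilyl chloride, CC(C)(C)[Si](C)(C)Cl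
Why: Silylation of the primary alcohol; it keeps an alkoxide from capturing the sulfene formed in step 12 and from interfering in steps 14 and 16.

Step 12
Reactants: 16 silyl ether acetal mesylate
Product: 17 4-[(2R,3S)-3-{[(tert-butyldimethylsilyl)oxy]methyl}-5-(dimethoxymethyl)-7-methoxy-2,3-dihydro-1-benzofuran-2-yl]-2,6-dimethoxyphenol
Conditions: LiN(i-Pr)2 (3 equiv), THF, −78 to 0 °C; aq. NH4Cl
Reagents that add atoms: none
Why: Cleavage of an aryl mesylate by deprotonation of the sulfonyl methyl group and E1cB loss of the phenoxide (sulfene mechanism). This avoids nucleophilic attack at sulfur, which the two ortho methoxy groups hinder, and spares the acetal and the silyl ether.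

Step 13
Reactants: 18 (4R)-4-benzyl-1,3-oxazolidin-2-one
Product: 19 (4R)-4-benzyl-3-(bromoacetyl)-1,3-oxazolidin-2-one
Conditions: n-BuLi, THF, −78 °C; then BrCH2COBr
Reagents that add atoms: bromoacetyl bromide, BrCC(Br)=O
Why: N-Acylation of the lithiated oxazolidinone with an acid bromide; the stereocentre of the auxiliary is not involved.

Step 14
Reactants: 17 ring B phenol; 19 (4R)-4-benzyl-3-(bromoacetyl)-1,3-oxazolidin-2-one
Product: 20 (4R)-4-benzyl-3-[2-(4-{(2R,3S)-3-[(tert-butyldimethylsilyloxy)methyl]-5-(dimethoxymethyl)-7-methoxy-2,3-dihydro-1-benzofuran-2-yl}-2,6-dimethoxyphenoxy)acetyl]-1,3-oxazolidin-2-one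
Conditions: K2CO3, MeCN, rt
Reagents that add atoms: none
Why: Williamson ether synthesis: SN2 displacement of bromide at a primary, carbonyl-activated carbon by the phenoxide, fast enough at rt to outrun base-induced opening of ring D through a quinone methide.

Step 15
Reactants: 21 vanillin (4-hydroxy-3-methoxybenzaldehyde)
Product: 22 3-methoxy-4-[(triisopropylsilyl)oxy]benzaldehyde
Conditions: TIPSCl, imidazole, DMF, rt
Reagents that add atoms: triisopropylsilyl chloride, CC(C)[Si](Cl)(C(C)C)C(C)C
Why: Silylation of the phenol, which would otherwise quench the enolate and the base of step 16.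

Step 16
Reactants: 20 aryloxyacetyl imide; 22 3-methoxy-4-[(triisopropylsilyl)oxy]benzaldehyde
Product: 24 (4R)-4-benzyl-3-[(2S,3S)-2-(4-{(2R,3S)-3-[(tert-butyldimethylsilyloxy)methyl]-5-(dimethoxymethyl)-7-methoxy-2,3-dihydro-1-benzofuran-2-yl}-2,6-dimethoxyphenoxy)-3-hydroxy-3-{3-methoxy-4-[(triisopropylsilyl)oxy]phenyl}propanoyl]-1,3-oxazolidin-2-one, via trimethylsilyl ether 23 (not isolated)
Conditions: MgCl2 (20 mol%), Et3N, Me3SiCl, EtOAc, rt; then PPTS, MeOH, 0 °C
Reagents that add atoms: none
Why: Proposed new method: the magnesium-halide-catalysed direct anti aldol addition of chiral N-acyloxazolidinones to aromatic aldehydes, known for N-propionyl and other α-alkyl acyl groups, is applied here to an α-aryloxyacetyl imide; the closest known reactions are that anti aldol and the boron-mediated syn aldol of aryloxyacetyl oxazolidinones. Et3N should enolise the magnesium-chelated imide to the Z enolate (the aryloxy group raises the acidity and its hindered oxygen is a poor ligand), the aldehyde should add through the chelated boat-like transition state on the face opposite the benzyl group, and silylation of the aldolate by Me3SiCl makes the addition irreversible and turns the catalyst over. With the (4R)-auxiliary this face and the anti topology give the (2S,3S) adduct, which carries C8′ and C7′ of the target; brief methanolysis then removes the trimethylsilyl ether while the dimethyl acetal is stable in methanol.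

Step 17
Reactants: 24 anti aldol adduct
Product: 25 (1S,2R)-2-(4-{(2R,3S)-3-[(tert-butyldimethylsilyloxy)methyl]-5-(dimethoxymethyl)-7-methoxy-2,3-dihydro-1-benzofuran-2-yl}-2,6-dimethoxyphenoxy)-1-{3-methoxy-4-[(triisopropylsilyl)oxy]phenyl}propane-1,3-diol
Conditions: LiBH4, MeOH (2 equiv), THF, 0 °C
Reagents that add atoms: none
Why: Reductive cleavage of the N-acyloxazolidinone to the primary alcohol; the exocyclic imide carbonyl is reduced selectively, the medium is not basic enough for retro-aldol cleavage, and the acetal and silyl ethers are inert.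

Step 18
Reactants: 25 protected diol
Product: 27 (2R,3S)-2-(4-{[(1S,2R)-1,3-dihydroxy-1-(4-hydroxy-3-methoxyphenyl)propan-2-yl]oxy}-3,5-dimethoxyphenyl)-3-(hydroxymethyl)-7-methoxy-2,3-dihydro-1-benzofuran-5-carbaldehyde, via desilylated acetal 26 (not isolated)
Conditions: Bu4NF, AcOH, THF, 0 °C to rt; then AcOH/H2O, rt
Reagents that add atoms: water, O
Why: Fluoride cleaves the aryl and the alkyl silyl ether under acetic acid buffering, and dilute aqueous acetic acid then hydrolyses the dimethyl acetal of the electron-rich aryl aldehyde. The conditions are kept mild because the free ring A phenol makes the C7′ carbinol prone to ionisation.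

## Compound list

1 | 1-(2-hydroxy-3-methoxyphenyl)ethan-1-one | CC(=O)c1cccc(OC)c1O | starting material
2 | 1-(5-bromo-2-hydroxy-3-methoxyphenyl)ethan-1-one | CC(=O)c1cc(Br)cc(OC)c1O | intermediate
3 | methyl 3-acetyl-4-hydroxy-5-methoxybenzoate | CC(=O)c1cc(cc(OC)c1O)C(=O)OC | intermediate
4 | methyl 3-[(2E)-3-(dimethylamino)prop-2-enoyl]-4-hydroxy-5-methoxybenzoate | CN(C)/C=C/C(=O)c1cc(cc(OC)c1O)C(=O)OC | intermediate
5 | methyl 8-methoxy-4-oxo-4H-chromene-6-carboxylate | COC(=O)c1cc(OC)c2occc(=O)c2c1 | intermediate
6 | 4-bromo-2,6-dimethoxyphenol | COc1cc(Br)cc(OC)c1O | starting material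
7 | 4-bromo-2,6-dimethoxyphenyl methanesulfonate | COc1cc(Br)cc(OC)c1OS(C)(=O)=O | intermediate
8 | [4-(methanesulfonyloxy)-3,5-dimethoxyphenyl]boronic acid | COc1cc(cc(OC)c1OS(C)(=O)=O)B(O)O | intermediate
9 | methyl (2R)-2-[4-(methanesulfonyloxy)-3,5-dimethoxyphenyl]-8-methoxy-4-oxo-3,4-dihydro-2H-chromene-6-carboxylate | COc1cc(cc(OC)c1OS(C)(=O)=O)[C@@H]1Oc2c(OC)cc(C(=O)OC)cc2C(=O)C1 | intermediate
10 | methyl (2R)-2-[4-(methanesulfonyloxy)-3,5-dimethoxyphenyl]-4,8-dimethoxy-2H-chromene-6-carboxylate | COc1cc(cc(OC)c1OS(C)(=O)=O)[C@@H]1Oc2c(OC)cc(C(=O)OC)cc2C(OC)=C1 | intermediate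
11 | methyl 3-[acetoxy(phenyl)-λ3-iodanyl]-2-[4-(methanesulfonyloxy)-3,5-dimethoxyphenyl]-4,4,8-trimethoxy-3,4-dihydro-2H-chromene-6-carboxylate, iodane trans to ring B, C2 arranged as in 9, acetate drawn as the second ligand on iodine | COc1cc(cc(OC)c1OS(C)(=O)=O)[C@@H]1Oc2c(OC)cc(C(=O)OC)cc2C(OC)(OC)[C@H]1I(OC(C)=O)c1ccccc1 | intermediate
12 | dimethyl (2R,3R)-2-[4-(methanesulfonyloxy)-3,5-dimethoxyphenyl]-7-methoxy-2,3-dihydro-1-benzofuran-3,5-dicarboxylate (trans) | COc1cc(cc(OC)c1OS(C)(=O)=O)[C@@H]1Oc2c(OC)cc(C(=O)OC)cc2[C@H]1C(=O)OC | intermediate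
13 | 4-[(2R,3S)-3,5-bis(hydroxymethyl)-7-methoxy-2,3-dihydro-1-benzofuran-2-yl]-2,6-dimethoxyphenyl methanesulfonate | COc1cc(cc(OC)c1OS(C)(=O)=O)[C@@H]1Oc2c(OC)cc(CO)cc2[C@H]1CO | intermediate
14 | 4-[(2R,3S)-5-formyl-3-(hydroxymethyl)-7-methoxy-2,3-dihydro-1-benzofuran-2-yl]-2,6-dimethoxyphenyl methanesulfonate | COc1cc(cc(OC)c1OS(C)(=O)=O)[C@@H]1Oc2c(OC)cc(C=O)cc2[C@H]1CO | intermediate
15 | 4-[(2R,3S)-5-(dimethoxymethyl)-3-(hydroxymethyl)-7-methoxy-2,3-dihydro-1-benzofuran-2-yl]-2,6-dimethoxyphenyl methanesulfonate | COc1cc(cc(OC)c1OS(C)(=O)=O)[C@@H]1Oc2c(OC)cc(C(OC)OC)cc2[C@H]1CO | intermediate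
16 | 4-[(2R,3S)-3-{[(tert-butyldimethylsilyl)oxy]methyl}-5-(dimethoxymethyl)-7-methoxy-2,3-dihydro-1-benzofuran-2-yl]-2,6-dimethoxyphenyl methanesulfonate | COc1cc(cc(OC)c1OS(C)(=O)=O)[C@@H]1Oc2c(OC)cc(C(OC)OC)cc2[C@H]1CO[Si](C)(C)C(C)(C)C | intermediate
17 | 4-[(2R,3S)-3-{[(tert-butyldimethylsilyl)oxy]methyl}-5-(dimethoxymethyl)-7-methoxy-2,3-dihydro-1-benzofuran-2-yl]-2,6-dimethoxyphenol | COc1cc(cc(OC)c1O)[C@@H]1Oc2c(OC)cc(C(OC)OC)cc2[C@H]1CO[Si](C)(C)C(C)(C)C | intermediate
18 | (4R)-4-benzyl-1,3-oxazolidin-2-one | O=C1OC[C@@H](Cc2ccccc2)N1 | starting material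
19 | (4R)-4-benzyl-3-(bromoacetyl)-1,3-oxazolidin-2-one | O=C1OC[C@@H](Cc2ccccc2)N1C(=O)CBr | intermediate
20 | (4R)-4-benzyl-3-[2-(4-{(2R,3S)-3-[(tert-butyldimethylsilyloxy)methyl]-5-(dimethoxymethyl)-7-methoxy-2,3-dihydro-1-benzofuran-2-yl}-2,6-dimethoxyphenoxy)acetyl]-1,3-oxazolidin-2-one | COc1cc(cc(OC)c1OCC(=O)N1[C@H](Cc2ccccc2)COC1=O)[C@@H]1Oc2c(OC)cc(C(OC)OC)cc2[C@H]1CO[Si](C)(C)C(C)(C)C | intermediate
21 | vanillin (4-hydroxy-3-methoxybenzaldehyde) | COc1cc(C=O)ccc1O | starting material
22 | 3-methoxy-4-[(triisopropylsilyl)oxy]benzaldehyde | COc1cc(C=O)ccc1O[Si](C(C)C)(C(C)C)C(C)C | intermediate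
23 | O-trimethylsilyl ether of 24 at the C7′ hydroxyl group | COc1cc([C@H](O[Si](C)(C)C)[C@@H](C(=O)N5[C@H](Cc6ccccc6)COC5=O)Oc2c(OC)cc([C@@H]3Oc4c(OC)cc(C(OC)OC)cc4[C@H]3CO[Si](C)(C)C(C)(C)C)cc2OC)ccc1O[Si](C(C)C)(C(C)C)C(C)C | intermediate
24 | (4R)-4-benzyl-3-[(2S,3S)-2-(4-{(2R,3S)-3-[(tert-butyldimethylsilyloxy)methyl]-5-(dimethoxymethyl)-7-methoxy-2,3-dihydro-1-benzofuran-2-yl}-2,6-dimethoxyphenoxy)-3-hydroxy-3-{3-methoxy-4-[(triisopropylsilyl)oxy]phenyl}propanoyl]-1,3-oxazolidin-2-one | COc1cc([C@H](O)[C@@H](C(=O)N5[C@H](Cc6ccccc6)COC5=O)Oc2c(OC)cc([C@@H]3Oc4c(OC)cc(C(OC)OC)cc4[C@H]3CO[Si](C)(C)C(C)(C)C)cc2OC)ccc1O[Si](C(C)C)(C(C)C)C(C)C | intermediate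
25 | (1S,2R)-2-(4-{(2R,3S)-3-[(tert-butyldimethylsilyloxy)methyl]-5-(dimethoxymethyl)-7-methoxy-2,3-dihydro-1-benzofuran-2-yl}-2,6-dimethoxyphenoxy)-1-{3-methoxy-4-[(triisopropylsilyl)oxy]phenyl}propane-1,3-diol | COc1cc([C@H](O)[C@@H](CO)Oc2c(OC)cc([C@@H]3Oc4c(OC)cc(C(OC)OC)cc4[C@H]3CO[Si](C)(C)C(C)(C)C)cc2OC)ccc1O[Si](C(C)C)(C(C)C)C(C)C | intermediate
26 | (1S,2R)-2-{4-[(2R,3S)-5-(dimethoxymethyl)-3-(hydroxymethyl)-7-methoxy-2,3-dihydro-1-benzofuran-2-yl]-2,6-dimethoxyphenoxy}-1-(4-hydroxy-3-methoxyphenyl)propane-1,3-diol | COc1cc([C@H](O)[C@@H](CO)Oc2c(OC)cc([C@@H]3Oc4c(OC)cc(C(OC)OC)cc4[C@H]3CO)cc2OC)ccc1O | intermediate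
27 | (2R,3S)-2-(4-{[(1S,2R)-1,3-dihydroxy-1-(4-hydroxy-3-methoxyphenyl)propan-2-yl]oxy}-3,5-dimethoxyphenyl)-3-(hydroxymethyl)-7-methoxy-2,3-dihydro-1-benzofuran-5-carbaldehyde | COc1cc([C@H](O)[C@@H](CO)Oc2c(OC)cc([C@@H]3Oc4c(OC)cc(C=O)cc4[C@H]3CO)cc2OC)ccc1O | target

## Step count and least certain steps

Total step count: 18. Longest linear sequence: 14 steps, from 1 to 27 through steps 1, 2, 3, 6, 7, 8, 9, 10, 11, 12, 14, 16, 17 and 18.

**Step 16 (anti glycolate aldol, beyond precedent).** The most likely failure is loss of diastereocontrol. The α-aryloxy oxygen may join the magnesium chelate and change the enolate or transition-state geometry, or the addition to the electron-rich aldehyde 22 may stay reversible before silylation, so that syn adduct or the wrong enolate face leaks in. Slow conversion is the second risk.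

The fallback uses known chemistry, sets out from 17 and comes back at 27. Phenol 17 would be alkylated (K2CO3, MeCN) with (4S)-4-benzyl-3-(bromoacetyl)-1,3-oxazolidin-2-one F1 to the diastereomeric aryloxyacetyl imide F2. Its dibutylboron enolate (Bu2BOTf, i-Pr2NEt, CH2Cl2, −78 to 0 °C) would add to 22 in the established syn sense to give the (2S,3R) adduct F3, in which C8′ is correct and C7′ is epimeric. LiBH4 would then give the threo diol F4, and TBSCl with imidazole would silylate its primary alcohol to the threo C9′ silyl ether F5. Mitsunobu inversion at C7′ (4-nitrobenzoic acid, PPh3, DIAD) would give the erythro 4-nitrobenzoate F6, and methanolysis (K2CO3, MeOH) the erythro C9′ silyl ether F7. The conditions of step 18 would take F7 to 27.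

**Step 7 (key step).** The most likely failure is that iodobenzene is lost from 11 faster than ring C migrates, because the ester para to O1 lowers the migratory aptitude of the ring C carbon. The result would be elimination to the flavone or methanol substitution at C3. A minor risk is partial racemisation of C2 by acid-induced ring opening before the ketone is ketalised.

The fallback sets out from 9 and comes back at 12, keeping the same skeletal change. Ketone 9 would be trifluoroacetylated at C3 (LiN(SiMe3)2, CF3CO2CH2CF3, THF, −78 °C) to the 3-trifluoroacetyl flavanone F8 and converted by detrifluoroacetylative diazo transfer (MsN3, Et3N, H2O, MeCN) into the 3-diazo flavanone F9. Photolysis of F9 in MeOH would trigger a Wolff rearrangement in which the same ring C carbon moves from C4 to C3. Methanol would add to the ring-contracted ketene to give 12 together with the cis diester F10, which would be equilibrated to 12 with a catalytic amount of DBU at low temperature.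

**Step 6 (asymmetric conjugate addition).** The most likely failures are protodeboronation of the 3,4,5-trisubstituted boronic acid 8 outpacing a slow insertion, and insufficient facial discrimination, since the sense and level of induction are inferred by analogy.

The fallback sets out from 3 and comes back at 9. Syringaldehyde F11 would be mesylated (MsCl, Et3N) to 4-formyl-2,6-dimethoxyphenyl methanesulfonate F12. Pyrrolidine-mediated aldol condensation of 3 with F12 (MeOH, reflux) would give the 2′-hydroxychalcone F13, which closes by oxa-Michael addition to the racemic flavanone F14. The enantiomers of F14 would be separated by preparative chromatography on a chiral stationary phase to give 9, and the unwanted enantiomer would be recycled by base-induced equilibration through F13.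

**Step 2 (methoxycarbonylation).** The most likely failure is slow oxidative addition into the electron-rich bromophenol, which is present largely as its phenoxide, with catalyst decay before conversion is complete.

The fallback sets out from a different commercial starting material and comes back at 3. Methyl vanillate F15 would be iodinated ortho to the phenol (N-iodosuccinimide, cat. CF3CO2H, MeCN) to methyl 4-hydroxy-3-iodo-5-methoxybenzoate F16. Stille coupling with tributyl(1-ethoxyvinyl)stannane (PdCl2(PPh3)2, toluene, 100 °C) would give the enol ether methyl 3-(1-ethoxyethenyl)-4-hydroxy-5-methoxybenzoate F17, which 1 M HCl hydrolyses to 3.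

## Further compounds

F1 | step 16 | (4S)-4-benzyl-3-(bromoacetyl)-1,3-oxazolidin-2-one | O=C1OC[C@H](Cc2ccccc2)N1C(=O)CBr
F2 | step 16 | (4S)-4-benzyl-3-[2-(4-{(2R,3S)-3-[(tert-butyldimethylsilyloxy)methyl]-5-(dimethoxymethyl)-7-methoxy-2,3-dihydro-1-benzofuran-2-yl}-2,6-dimethoxyphenoxy)acetyl]-1,3-oxazolidin-2-one | COc1cc(cc(OC)c1OCC(=O)N1[C@@H](Cc2ccccc2)COC1=O)[C@@H]1Oc2c(OC)cc(C(OC)OC)cc2[C@H]1CO[Si](C)(C)C(C)(C)C
F3 | step 16 | (4S)-4-benzyl-3-[(2S,3R)-2-(aryloxy)-3-hydroxy-3-{3-methoxy-4-[(triisopropylsilyl)oxy]phenyl}propanoyl]-1,3-oxazolidin-2-one, syn adduct, aryloxy group as in 24 | COc1cc([C@@H](O)[C@@H](C(=O)N5[C@@H](Cc6ccccc6)COC5=O)Oc2c(OC)cc([C@@H]3Oc4c(OC)cc(C(OC)OC)cc4[C@H]3CO[Si](C)(C)C(C)(C)C)cc2OC)ccc1O[Si](C(C)C)(C(C)C)C(C)C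
F4 | step 16 | (1R,2R)-threo epimer of 25 at C7′ | COc1cc([C@@H](O)[C@@H](CO)Oc2c(OC)cc([C@@H]3Oc4c(OC)cc(C(OC)OC)cc4[C@H]3CO[Si](C)(C)C(C)(C)C)cc2OC)ccc1O[Si](C(C)C)(C(C)C)C(C)C
F5 | step 16 | C9′ tert-butyldimethylsilyl ether of F4, (1R,2R) | COc1cc([C@@H](O)[C@@H](CO[Si](C)(C)C(C)(C)C)Oc2c(OC)cc([C@@H]3Oc4c(OC)cc(C(OC)OC)cc4[C@H]3CO[Si](C)(C)C(C)(C)C)cc2OC)ccc1O[Si](C(C)C)(C(C)C)C(C)C
F6 | step 16 | (1S,2R)-erythro C7′ 4-nitrobenzoate, C9′ tert-butyldimethylsilyl ether | COc1cc([C@H](OC(=O)c5ccc(cc5)[N+](=O)[O-])[C@@H](CO[Si](C)(C)C(C)(C)C)Oc2c(OC)cc([C@@H]3Oc4c(OC)cc(C(OC)OC)cc4[C@H]3CO[Si](C)(C)C(C)(C)C)cc2OC)ccc1O[Si](C(C)C)(C(C)C)C(C)C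
F7 | step 16 | C9′ tert-butyldimethylsilyl ether of 25, (1S,2R) | COc1cc([C@H](O)[C@@H](CO[Si](C)(C)C(C)(C)C)Oc2c(OC)cc([C@@H]3Oc4c(OC)cc(C(OC)OC)cc4[C@H]3CO[Si](C)(C)C(C)(C)C)cc2OC)ccc1O[Si](C(C)C)(C(C)C)C(C)C
F8 | step 7 | methyl (2R)-2-[4-(methanesulfonyloxy)-3,5-dimethoxyphenyl]-8-methoxy-4-oxo-3-(trifluoroacetyl)-3,4-dihydro-2H-chromene-6-carboxylate, C3 unassigned | COc1cc(cc(OC)c1OS(C)(=O)=O)[C@@H]1Oc2c(OC)cc(C(=O)OC)cc2C(=O)C1C(=O)C(F)(F)F
F9 | step 7 | methyl 3-diazo-2-[4-(methanesulfonyloxy)-3,5-dimethoxyphenyl]-8-methoxy-4-oxo-3,4-dihydro-2H-chromene-6-carboxylate, C2 arranged as in 9 (descriptor 2S by priority change) | COc1cc(cc(OC)c1OS(C)(=O)=O)[C@@H]1Oc2c(OC)cc(C(=O)OC)cc2C(=O)C1=[N+]=[N-]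
F10 | step 7 | dimethyl (2R,3S)-2-[4-(methanesulfonyloxy)-3,5-dimethoxyphenyl]-7-methoxy-2,3-dihydro-1-benzofuran-3,5-dicarboxylate (cis) | COc1cc(cc(OC)c1OS(C)(=O)=O)[C@@H]1Oc2c(OC)cc(C(=O)OC)cc2[C@@H]1C(=O)OC
F11 | step 6 | syringaldehyde (4-hydroxy-3,5-dimethoxybenzaldehyde) | COc1cc(C=O)cc(OC)c1O
F12 | step 6 | 4-formyl-2,6-dimethoxyphenyl methanesulfonate | COc1cc(C=O)cc(OC)c1OS(C)(=O)=O
F13 | step 6 | methyl 4-hydroxy-3-{(2E)-3-[4-(methanesulfonyloxy)-3,5-dimethoxyphenyl]prop-2-enoyl}-5-methoxybenzoate | COc1cc(/C=C/C(=O)c2cc(cc(OC)c2O)C(=O)OC)cc(OC)c1OS(C)(=O)=O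
F14 | step 6 | racemic methyl 2-[4-(methanesulfonyloxy)-3,5-dimethoxyphenyl]-8-methoxy-4-oxo-3,4-dihydro-2H-chromene-6-carboxylate | COc1cc(cc(OC)c1OS(C)(=O)=O)C1Oc2c(OC)cc(C(=O)OC)cc2C(=O)C1
F15 | step 2 | methyl vanillate (methyl 4-hydroxy-3-methoxybenzoate) | COC(=O)c1ccc(O)c(OC)c1
F16 | step 2 | methyl 4-hydroxy-3-iodo-5-methoxybenzoate | COC(=O)c1cc(I)c(O)c(OC)c1
F17 | step 2 | methyl 3-(1-ethoxyethenyl)-4-hydroxy-5-methoxybenzoate | CCOC(=C)c1cc(cc(OC)c1O)C(=O)OC
A1 | alternative 1 | (4S,5R)-5-(4-formyl-2,6-dimethoxyphenoxy)-4-{3-methoxy-4-[(triisopropylsilyl)oxy]phenyl}-1,3-dioxan-2-one (trans) | COc1cc(ccc1O[Si](C(C)C)(C(C)C)C(C)C)[C@@H]1OC(=O)OC[C@H]1Oc1c(OC)cc(C=O)cc1OC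
A2 | alternative 1 | tert-butyl (2S)-2-(4-formyl-2,6-dimethoxyphenoxy)-3-{3-methoxy-4-[(triisopropylsilyl)oxy]phenyl}propyl carbonate | CC(C)(C)OC(=O)OC[C@H](Cc1ccc(O[Si](C(C)C)(C(C)C)C(C)C)c(OC)c1)Oc1c(OC)cc(C=O)cc1OC
A3 | alternative 2 | tert-butyl{4-[(2R,3S)-5-bromo-7-methoxy-3-{[(triisopropylsilyl)oxy]methyl}-2,3-dihydro-1-benzofuran-2-yl]-2,6-dimethoxyphenoxy}dimethylsilane (trans) | COc1cc(cc(OC)c1O[Si](C)(C)C(C)(C)C)[C@@H]1Oc2c(OC)cc(Br)cc2[C@H]1CO[Si](C(C)C)(C(C)C)C(C)C
A4 | alternative 2 | racemic 4-bromo-2-methoxy-6-[1-(4-methylbenzenesulfonyl)-2-(triisopropylsilyloxy)ethyl]phenol | COc1cc(Br)cc(C(CO[Si](C(C)C)(C(C)C)C(C)C)S(=O)(=O)c2ccc(C)cc2)c1O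
A5 | alternative 2 | (2R,5R)-1-{[4-(tert-butyldimethylsilyloxy)-3,5-dimethoxyphenyl]methyl}-2,5-dimethylthiolan-1-ium tetrafluoroborate | C[C@@H]1CC[C@@H](C)[S+]1Cc1cc(OC)c(O[Si](C)(C)C(C)(C)C)c(OC)c1.F[B-](F)(F)F
A6 | alternative 3 | {(2R,3S)-2-[3,5-dimethoxy-4-(prop-2-en-1-yloxy)phenyl]-5-formyl-7-methoxy-2,3-dihydro-1-benzofuran-3-yl}methyl 2,2-dimethylpropanoate (trans) | COc1cc(cc(OC)c1OCC=C)[C@@H]1Oc2c(OC)cc(C=O)cc2[C@H]1COC(=O)C(C)(C)C
A7 | alternative 3 | (2S)-3-[3,5-dimethoxy-4-(prop-2-en-1-yloxy)phenyl]-2-(5-formyl-2-hydroxy-3-methoxyphenyl)propyl 2,2-dimethylpropanoate | COc1cc(C[C@H](COC(=O)C(C)(C)C)c2cc(C=O)cc(OC)c2O)cc(OC)c1OCC=C
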